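**Retrosynthetic overview**
1. C3–C(sp) bond: Sonogashira disconnection to a 3‑iodofuran and but‑3‑yn‑2‑one.
2. Furan, the only ring formed (step 2; both phenyl rings are bought): 5‑endo‑dig iodocyclisation, O‑demethylation and dehydration of an acyclic 5‑hydroxy‑4‑methoxy‑hepta‑2,6‑diyn‑1‑one.
3. Key C4–C5 bond: both carbons carry oxygen and are normally electrophilic. C5 is used with inverted polarity as an α‑methoxypropargyl carbanion (d1, a masked alkynoyl anion) that adds 1,2 to the ketone carbon of 4‑phenylbut‑3‑yn‑2‑one.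
4. The carbanion is the propargylic end of dilithiated methyl propargyl ether. Its acetylide end is benzoylated in the same flask with a Weinreb amide.

**Assumption:** the SMILES has no stereocentre, so capillaridin A is achiral and there is no enantiomer to select. The sp3 stereocentres of intermediates are carried as racemic diastereomer mixtures and disappear on aromatisation.

**Step 1**
Reactants: 1 methyl propargyl ether (3‑methoxyprop‑1‑yne); 2 4‑phenylbut‑3‑yn‑2‑one; 3 N‑methoxy‑N‑methylbenzamide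
Product: 7 5‑hydroxy‑4‑methoxy‑5‑methyl‑1,7‑diphenylhepta‑2,6‑diyn‑1‑one, via dilithiated methyl propargyl ether 4 (not isolated), via lithium alkoxide acetylide 5 (not isolated), via Weinreb tetrahedral adduct 6 (not isolated)
Conditions: 1 (1.05 equiv), s‑BuLi (2.1 equiv), TMEDA, THF, −78 °C; then 2 (1.0 equiv), −78 °C; then 3 (1.3 equiv), −78 to 0 °C; AcOH, −78 °C
Reagents that add atoms: none
Why: Proposed new method: double deprotonation gives the 1,3‑dianion 4, whose more basic α‑methoxy propargylic carbon (d1 synthon, masked alkynoyl anion) adds 1,2 to the ketone carbonyl of 2 and so joins two oxygen‑bearing, normally electrophilic carbons (future C5 and C4); only the α‑carbon can attack because the γ‑terminus is already the acetylide, the surviving acetylide 5 is acylated by 3, and chelate 6 masks the retro‑aldol‑prone ynone until the cold acidic quench; the closest known reaction types are sequential trapping of 1,3‑dilithiopropyne and of dilithiated propargyl sulfides, carbonyl addition of α‑lithiated propargyl ethers, and the Weinreb ketone synthesis; the two new stereocentres form as a racemic diastereomer mixture, which does not matter because both are erased in step 2.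

**Step 2**
Reactants: 7 5‑hydroxy‑4‑methoxy‑5‑methyl‑1,7‑diphenylhepta‑2,6‑diyn‑1‑one
Product: 10 3‑(4‑iodo‑3‑methyl‑5‑phenylfuran‑2‑yl)‑1‑phenylprop‑2‑yn‑1‑one, via methyloxonium iodide 8 (not isolated), via iododihydrofuranol 9 (not isolated)
Conditions: I2 (2.5 equiv), NaHCO3, MeCN, 0 °C to rt
Reagents that add atoms: iodine, II
Why: Larock‑type electrophilic 5‑endo‑dig iodocyclisation, in which I+ activates the electron‑rich aryl alkyne rather than the electron‑poor ynone, the ether oxygen attacks the benzylic alkyne carbon, iodide demethylates oxonium 8 as with 2‑alkynylanisoles, and the tertiary allylic alcohol 9 loses water spontaneously as in the iodocyclisation of 3‑alkyne‑1,2‑diols to β‑iodofurans (oxygen‑assisted ionisation, acidified C5–H, aromatisation); no stereocentre remains.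

**Step 3**
Reactants: 10 3‑(4‑iodo‑3‑methyl‑5‑phenylfuran‑2‑yl)‑1‑phenylprop‑2‑yn‑1‑one; 11 but‑3‑yn‑2‑one
Product: 12 capillaridin A, 4‑[4‑methyl‑5‑(3‑oxo‑3‑phenylprop‑1‑yn‑1‑yl)‑2‑phenylfuran‑3‑yl]but‑3‑yn‑2‑one
Conditions: PdCl2(PPh3)2 (5 mol %), CuI (10 mol %), Et3N (3 equiv), THF, slow addition of 11 (3 equiv), rt to 40 °C
Reagents that add atoms: none
Why: Sonogashira coupling of a heteroaryl iodide with a terminal ynone, where the C–I bond is the only oxidative‑addition site, the tertiary amine cannot form a stable Michael adduct with either ynone, slow addition limits oligomerisation and Glaser coupling of 11, and no stereocentre is created.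

**Compound list**
1 | methyl propargyl ether (3‑methoxyprop‑1‑yne) | C#CCOC | starting material
2 | 4‑phenylbut‑3‑yn‑2‑one | CC(=O)C#Cc1ccccc1 | starting material
3 | N‑methoxy‑N‑methylbenzamide | CON(C)C(=O)c1ccccc1 | starting material
4 | 1,3‑dilithio‑3‑methoxyprop‑1‑yne | [Li]C#CC([Li])OC | intermediate
5 | dilithium salt (alkoxide and acetylide) of 4‑methoxy‑3‑methyl‑1‑phenylhexa‑1,5‑diyn‑3‑ol | [Li]C#CC(OC)C(C)(O[Li])C#Cc1ccccc1 | intermediate
6 | dilithium tetrahedral adduct of 5 with 3 | CON(C)C(O[Li])(c1ccccc1)C#CC(OC)C(C)(O[Li])C#Cc1ccccc1 | intermediate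
7 | 5‑hydroxy‑4‑methoxy‑5‑methyl‑1,7‑diphenylhepta‑2,6‑diyn‑1‑one (racemic, diastereomer mixture) | CC(O)(C#Cc1ccccc1)C(OC)C#CC(=O)c1ccccc1 | intermediate
8 | 3‑hydroxy‑4‑iodo‑1,3‑dimethyl‑2‑(3‑oxo‑3‑phenylprop‑1‑yn‑1‑yl)‑5‑phenyl‑2,3‑dihydrofuran‑1‑ium iodide | CC1(O)C(C#CC(=O)c2ccccc2)[O+](C)C(c2ccccc2)=C1I.[I-] | intermediate
9 | 3‑(3‑hydroxy‑4‑iodo‑3‑methyl‑5‑phenyl‑2,3‑dihydrofuran‑2‑yl)‑1‑phenylprop‑2‑yn‑1‑one | CC1(O)C(C#CC(=O)c2ccccc2)OC(c2ccccc2)=C1I | intermediate
10 | 3‑(4‑iodo‑3‑methyl‑5‑phenylfuran‑2‑yl)‑1‑phenylprop‑2‑yn‑1‑one | Cc1c(C#CC(=O)c2ccccc2)oc(-c2ccccc2)c1I | intermediate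
11 | but‑3‑yn‑2‑one | CC(=O)C#C | starting material
12 | capillaridin A (achiral) | CC(=O)C#Cc1c(-c2ccccc2)oc(C#CC(=O)c2ccccc2)c1C | target

**Total step count:** 3. **Longest linear sequence:** 3.

**Steps most likely to fail (most risky first: 1, 2, 3)**

Step 1 can fail in two ways. The second deprotonation of 1 may be incomplete, or the dianion may enolise 2 instead of adding to it. The fallback sets out from 1 and 2 and comes back at 7. It keeps the same C4–C5 bond but replaces the dianion by a capped mono‑anion and moves the benzoylation to a separate catalytic step.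
- 1 is C‑silylated (n‑BuLi, TMSCl) to 3‑methoxy‑1‑(trimethylsilyl)prop‑1‑yne F1.
- A single deprotonation (s‑BuLi, −78 °C) and ZnBr2 give [3‑methoxy‑1‑(trimethylsilyl)propa‑1,2‑dien‑1‑yl]zinc bromide F2.
- SE2′ addition of F2 to 2 gives 4‑methoxy‑3‑methyl‑1‑phenyl‑6‑(trimethylsilyl)hexa‑1,5‑diyn‑3‑ol F3.
- K2CO3/MeOH frees 4‑methoxy‑3‑methyl‑1‑phenylhexa‑1,5‑diyn‑3‑ol F4.
- An acyl Sonogashira coupling with benzoyl chloride (PdCl2(PPh3)2, CuI, Et3N) gives 7.

Step 2 can fail because the methyl ether oxygen, deactivated by the neighbouring ynone, may be too poor a nucleophile or may demethylate too slowly. The fallback sets out from 7 and comes back at 10. The ring oxygen is then taken from the C2 side and the methoxy group becomes a leaving group.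
- A gold‑catalysed Meyer–Schuster rearrangement (Ph3PAuNTf2, MeOH 1 equiv, toluene) gives 4‑methoxy‑3‑methyl‑1,7‑diphenylhept‑2‑en‑5‑yne‑1,7‑dione F5. This is a tautomer of the mono‑enol ether of the Paal–Knorr diketone.
- Catalytic p‑TsOH closes F5, with loss of methanol, to 3‑(3‑methyl‑5‑phenylfuran‑2‑yl)‑1‑phenylprop‑2‑yn‑1‑one F6.
- NIS (catalytic TFA, MeCN) iodinates the only free ring position of F6 to give 10.

Step 3 can fail because but‑3‑yn‑2‑one may oligomerise faster than it couples with the flanked iodide. The fallback sets out from 10 and comes back at 12. The coupling is run at the alcohol oxidation level.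
- Sonogashira coupling with racemic but‑3‑yn‑2‑ol gives 3‑[4‑(3‑hydroxybut‑1‑yn‑1‑yl)‑3‑methyl‑5‑phenylfuran‑2‑yl]‑1‑phenylprop‑2‑yn‑1‑one F7.
- Oxidation of the propargylic alcohol F7 with MnO2 (CH2Cl2, rt) gives 12.

**Further compounds**
F1 | step 1 | 3‑methoxy‑1‑(trimethylsilyl)prop‑1‑yne | COCC#C[Si](C)(C)C
F2 | step 1 | [3‑methoxy‑1‑(trimethylsilyl)propa‑1,2‑dien‑1‑yl]zinc bromide (racemic) | COC=C=C([Zn]Br)[Si](C)(C)C
F3 | step 1 | 4‑methoxy‑3‑methyl‑1‑phenyl‑6‑(trimethylsilyl)hexa‑1,5‑diyn‑3‑ol (racemic, diastereomer mixture) | CC(O)(C#Cc1ccccc1)C(OC)C#C[Si](C)(C)C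
F4 | step 1 | 4‑methoxy‑3‑methyl‑1‑phenylhexa‑1,5‑diyn‑3‑ol (racemic, diastereomer mixture) | CC(O)(C#Cc1ccccc1)C(OC)C#C
F5 | step 2 | 4‑methoxy‑3‑methyl‑1,7‑diphenylhept‑2‑en‑5‑yne‑1,7‑dione (racemic, E/Z mixture) | CC(=CC(=O)c1ccccc1)C(OC)C#CC(=O)c1ccccc1
F6 | step 2 | 3‑(3‑methyl‑5‑phenylfuran‑2‑yl)‑1‑phenylprop‑2‑yn‑1‑one | Cc1cc(-c2ccccc2)oc1C#CC(=O)c1ccccc1
F7 | step 3 | 3‑[4‑(3‑hydroxybut‑1‑yn‑1‑yl)‑3‑methyl‑5‑phenylfuran‑2‑yl]‑1‑phenylprop‑2‑yn‑1‑one (racemic) | CC(O)C#Cc1c(-c2ccccc2)oc(C#CC(=O)c2ccccc2)c1C
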